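**Retrosynthetic overview**
1. Ring A is the cyclohexadienone (C1 C=O, C2 butanoyl, C3 OH, C4 methyl/prenyl, C5 OH, C6 CH2) and ring B is the arene. The last disconnection is C6–CH2: a ring A monomer plus the ortho-quinone methide of ring B, released from a Mannich base.
2. Ring A is cut at C2–C3 and C4–C5 into a two-carbon unit (C3, C4) and a four-carbon unit (C5, C6, C1, C2 with its butanoyl group). Both bonds are acyl substitutions, at C3 and C5, and both form in one anionic cascade.
3. Enabling feature: carbonyl carbons alternate with nucleophilic carbons around ring A. The butanoyl oxygen therefore lies 1,5 to C5 along O=C–C2–C1–C6–C5, so this run can be carried as a 4-alkoxy-6-propyl-2-pyrone. Prenyl C2' lies gamma to C3, so C3–C4–C1'–C2' can be carried as a gamma-butyrolactone.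
4. With C2' at the aldehyde level, the lactone is a cyclic acetal bearing (−)-menthol, the only stereocontrol element. Both lactone oxygens leave inside the molecule: one becomes the butanoyl C=O, the other the side-chain CHO with loss of menthol. A Wittig reaction then completes the prenyl group.
5. Ring order: ring B is bought as phloroglucinol. The two temporary heterocycles (butyrolactone, pyrone) come first, and both are consumed when ring A forms.

Key step: step 6

Assumption: ring A compounds are mixtures of enol tautomers and each SMILES shows one of them. The descriptor at the quaternary carbon changes from S (silylethyl enol ethers) to R (free vinylogous acid and target) through CIP ranking only, not through any change in space.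

Step 1
Reactants: 1 5-hydroxyfuran-2(5H)-one; 2 (1R,2S,5R)-(−)-menthol
Product: 3 (5R)-5-[(1R,2S,5R)-menthyloxy]furan-2(5H)-one
Conditions: neat, 100 °C; crystallisation from petroleum ether, −20 °C; mother liquor re-equilibrated with cat. TsOH and crystallised again
Reagents that add atoms: none
Why: Acetal (pseudo-ester) formation from the cyclic hemiacetal, in which the two C5 epimers equilibrate through the oxocarbenium/open aldehyde form and the (5R)-epimer is the one that crystallises, so the acetal centre is set by crystallisation-driven selection against the fixed menthol centres.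

Step 2
Reactants: 3 (5R)-5-[(1R,2S,5R)-menthyloxy]furan-2(5H)-one
Product: 4 (5R)-5-[(1R,2S,5R)-menthyloxy]dihydrofuran-2(3H)-one
Conditions: H2 (1 atm), Pd/C (10 wt%), EtOAc, rt
Reagents that add atoms: none
Why: Heterogeneous hydrogenation of the conjugated C=C, which leaves acetal and lactone untouched and creates no stereocentre.

Step 3
Reactants: 4 (5R)-5-[(1R,2S,5R)-menthyloxy]dihydrofuran-2(3H)-one
Product: 5 (3RS,5R)-3-methyl-5-[(1R,2S,5R)-menthyloxy]dihydrofuran-2(3H)-one
Conditions: LiN(i-Pr)2 (1.05 equiv), THF, −78 °C; MeI, −78 to −40 °C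
Reagents that add atoms: iodomethane, CI
Why: Lactone enolate alkylation, whose new C3 centre should form mainly trans to the menthyloxy group but is irrelevant because enolisation in step 6 erases it.

Step 4
Reactants: 6 4-hydroxy-6-methyl-2H-pyran-2-one
Product: 7 4-hydroxy-6-propyl-2H-pyran-2-one
Conditions: LiN(i-Pr)2 (2.2 equiv), THF–DMPU, −78 to −20 °C; EtI, −78 °C to rt; 1 M HCl
Reagents that add atoms: iodoethane, CCI
Why: Dianion alkylation, in which the second deprotonation occurs at the vinylogous 6-methyl group and this more basic carbon is the site that is ethylated.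

Step 5
Reactants: 7 4-hydroxy-6-propyl-2H-pyran-2-one
Product: 8 6-propyl-4-[2-(trimethylsilyl)ethoxy]-2H-pyran-2-one
Conditions: Me3SiCH2CH2OH, PPh3, DIAD, THF, 0 °C to rt
Reagents that add atoms: 2-(trimethylsilyl)ethanol, C[Si](C)(C)CCO
Why: Mitsunobu etherification of the acidic 4-OH, which keeps the 2-pyrone form and installs a group that fluoride removes later at room temperature.

Step 6
Reactants: 5 (3RS,5R)-3-methyl-5-[(1R,2S,5R)-menthyloxy]dihydrofuran-2(3H)-one; 8 6-propyl-4-[2-(trimethylsilyl)ethoxy]-2H-pyran-2-one
Product: 12 2-[(1S)-3-butanoyl-2-hydroxy-1-methyl-6-oxo-4-[2-(trimethylsilyl)ethoxy]cyclohexa-2,4-dien-1-yl]acetaldehyde, via lithium enolate 9 (not isolated), via open-chain dienolate 10 (not isolated), via ring-closed hemiacetal 11 (not isolated)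
Conditions: 5, LiN(i-Pr)2 (1.05 equiv), THF, −78 °C; 8 (1.0 equiv), −78 °C to 23 °C; cold 0.5 M HCl to pH 4
Reagents that add atoms: none
Why: Proposed new method: the alpha-carbon of enolate 9 should attack the lactone carbonyl of pyrone 8 (future C5), acyl–oxygen cleavage unzips the pyrone to dienolate 10, the carbon next to the freed butanoyl enolate (future C2) then attacks the butyrolactone carbonyl (future C3), and hemiacetal 11 sheds menthol to give the aldehyde while the acidic triketone takes up the base, so the sequence ends in a thermodynamic sink. The closest known reaction types are acylation of carbanions by 4-alkoxy-2-pyrones at the ring carbonyl with ring opening, Claisen (Dieckmann) cyclisation of tetraketide esters to acylphloroglucinols, and anti-selective alpha-functionalisation of gamma-substituted butyrolactone enolates to quaternary centres; their union on two lactones in one flask is new. Ring A closes in the 6-(enolexo)-exo-trig mode, helped by the cis C6=C1 double bond that 10 inherits from the pyrone ring. The C4 stereocentre is set in the first C–C bond formation: the cyclic enolate has no E/Z ambiguity, and the menthyloxy group, held pseudoaxial by the anomeric effect, shields one face, so the pyrone adds anti to it and the (5R)-acetal maps onto the required C4 configuration. The step needs attack at pyrone position 2 rather than 4 or 6 and C- rather than O-acylation: the hard lithium enolate, the donor alkoxy group at position 4 and the propyl group at position 6 favour position 2, O-acylation is reversible, and in 10 only the future C2 reaches the lactone carbonyl through a six-membered transition state (the future C6 would give a four-membered ring). The acetal-type lactone is an activated ester with a good leaving group, which should let the stabilised dienolate cyclise at or below room temperature.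

Step 7
Reactants: 12 2-[(1S)-3-butanoyl-2-hydroxy-1-methyl-6-oxo-4-[2-(trimethylsilyl)ethoxy]cyclohexa-2,4-dien-1-yl]acetaldehyde
Product: 13 (6S)-4-butanoyl-5-hydroxy-6-methyl-6-(3-methylbut-2-en-1-yl)-3-[2-(trimethylsilyl)ethoxy]cyclohexa-2,4-dien-1-one
Conditions: i-PrPPh3I (3.0 equiv), n-BuLi (2.9 equiv), THF, 0 °C; 12, −78 °C to rt; cold 0.5 M HCl
Reagents that add atoms: isopropyltriphenylphosphonium iodide, CC(C)[P+](c1ccccc1)(c1ccccc1)c1ccccc1.[I-]
Why: Wittig olefination with a non-stabilised ylide, whose first equivalent deprotonates the enolised triketone and so masks all ring carbonyl groups as a delocalised anion, leaving only the aldehyde to be olefinated, with no alkene geometry at stake.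

Step 8
Reactants: 13 (6S)-4-butanoyl-5-hydroxy-6-methyl-6-(3-methylbut-2-en-1-yl)-3-[2-(trimethylsilyl)ethoxy]cyclohexa-2,4-dien-1-one
Product: 14 (4R)-2-butanoyl-3,5-dihydroxy-4-methyl-4-(3-methylbut-2-en-1-yl)cyclohexa-2,5-dien-1-one
Conditions: Bu4NF (2.5 equiv), THF, 0 °C to rt; cold 0.5 M HCl
Reagents that add atoms: none
Why: Fluoride-induced beta-elimination of the 2-(trimethylsilyl)ethyl vinylogous ester, as for the corresponding esters, which frees the vinylogous acid without acid (prenyl cyclisation) or heat (sigmatropic shift of the prenyl group) and leaves the quaternary centre untouched.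

Step 9
Reactants: 15 phloroglucinol
Product: 16 1-(2,4,6-trihydroxyphenyl)butan-1-one
Conditions: PrCOCl, AlCl3 (3.5 equiv), CH2Cl2–MeNO2, 0 to 40 °C; ice/HCl
Reagents that add atoms: butanoyl chloride, CCCC(=O)Cl
Why: Friedel–Crafts acylation that stops at the mono-ketone because the chelated acyl group deactivates the ring.

Step 10
Reactants: 16 1-(2,4,6-trihydroxyphenyl)butan-1-one
Product: 17 1-(2,6-dihydroxy-4-methoxyphenyl)butan-1-one
Conditions: Me2SO4 (1.0 equiv), K2CO3 (1.0 equiv), acetone, reflux
Reagents that add atoms: dimethyl sulfate, COS(=O)(=O)OC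
Why: Williamson-type O-methylation at the 4-OH, the most acidic hydroxyl and the only one not hydrogen-bonded to the ketone.

Step 11
Reactants: 17 1-(2,6-dihydroxy-4-methoxyphenyl)butan-1-one
Product: 18 1-{3-[(dimethylamino)methyl]-2,6-dihydroxy-4-methoxyphenyl}butan-1-one
Conditions: [CH2=NMe2]I (1.0 equiv), CH2Cl2, 0 °C to rt; aq NaHCO3
Reagents that add atoms: N,N-dimethylmethyleneiminium iodide, C=[N+](C)C.[I-]
Why: Mannich aminomethylation at one of the two equivalent free ring positions, with one equivalent of preformed iminium salt limiting double substitution.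

Step 12
Reactants: 14 (4R)-2-butanoyl-3,5-dihydroxy-4-methyl-4-(3-methylbut-2-en-1-yl)cyclohexa-2,5-dien-1-one; 18 1-{3-[(dimethylamino)methyl]-2,6-dihydroxy-4-methoxyphenyl}butan-1-one
Product: 20 elaphopilosin A, via ortho-quinone methide 19 (not isolated)
Conditions: toluene, 70 °C, N2 stream
Reagents that add atoms: none
Why: Mannich base to quinone methide alkylation of a cyclic beta-triketone, in which acid 14 protonates the amine, loss of dimethylamine gives 19, and C6 of 14, its only free nucleophilic ring carbon, adds to the methylene carbon while the quaternary C4 centre is not involved.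

**Compound list**
1 | 5-hydroxyfuran-2(5H)-one | O=C1C=CC(O)O1 | starting material
2 | (1R,2S,5R)-(−)-menthol | C[C@@H]1CC[C@H]([C@@H](C1)O)C(C)C | starting material
3 | (5R)-5-[(1R,2S,5R)-menthyloxy]furan-2(5H)-one | O=C1C=C[C@H](O[C@@H]2C[C@H](C)CC[C@H]2C(C)C)O1 | intermediate
4 | (5R)-5-[(1R,2S,5R)-menthyloxy]dihydrofuran-2(3H)-one | O=C1CC[C@H](O[C@@H]2C[C@H](C)CC[C@H]2C(C)C)O1 | intermediate
5 | (3RS,5R)-3-methyl-5-[(1R,2S,5R)-menthyloxy]dihydrofuran-2(3H)-one (C3 epimers) | CC1C[C@H](O[C@@H]2C[C@H](C)CC[C@H]2C(C)C)OC1=O | intermediate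
6 | 4-hydroxy-6-methyl-2H-pyran-2-one | CC1=CC(O)=CC(=O)O1 | starting material
7 | 4-hydroxy-6-propyl-2H-pyran-2-one | CCCC1=CC(O)=CC(=O)O1 | intermediate
8 | 6-propyl-4-[2-(trimethylsilyl)ethoxy]-2H-pyran-2-one | CCCC1=CC(OCC[Si](C)(C)C)=CC(=O)O1 | intermediate
9 | lithium enolate of 5 (acetal centre unchanged) | [Li+].CC1=C([O-])O[C@@H](O[C@@H]2C[C@H](C)CC[C@H]2C(C)C)C1 | intermediate
10 | lithium dienolate of (3R,5R)-3-methyl-5-menthyloxy-3-{(2E)-5-oxo-3-[2-(trimethylsilyl)ethoxy]oct-2-enoyl}dihydrofuran-2(3H)-one (acyl trans to menthyloxy) | [Li+].CCC/C([O-])=C/C(OCC[Si](C)(C)C)=C\C(=O)[C@@]1(C)C[C@H](O[C@@H]2C[C@H](C)CC[C@H]2C(C)C)OC1=O | intermediate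
11 | lithium salt of the ring A triketone carrying the CH2–CH(OH)(O-menthyl) side chain (both centres as in 10) | [Li+].CCCC(=O)C1=C([O-])[C@](C)(C[C@@H](O)O[C@@H]2C[C@H](C)CC[C@H]2C(C)C)C(=O)C=C1OCC[Si](C)(C)C | intermediate
12 | 2-[(1S)-3-butanoyl-2-hydroxy-1-methyl-6-oxo-4-[2-(trimethylsilyl)ethoxy]cyclohexa-2,4-dien-1-yl]acetaldehyde (may sit partly as the cyclic lactol) | CCCC(=O)C1=C(O)[C@](C)(CC=O)C(=O)C=C1OCC[Si](C)(C)C | intermediate
13 | (6S)-4-butanoyl-5-hydroxy-6-methyl-6-(3-methylbut-2-en-1-yl)-3-[2-(trimethylsilyl)ethoxy]cyclohexa-2,4-dien-1-one | CCCC(=O)C1=C(O)[C@](C)(CC=C(C)C)C(=O)C=C1OCC[Si](C)(C)C | intermediate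
14 | (4R)-2-butanoyl-3,5-dihydroxy-4-methyl-4-(3-methylbut-2-en-1-yl)cyclohexa-2,5-dien-1-one | CCCC(=O)C1=C(O)[C@](C)(CC=C(C)C)C(O)=CC1=O | intermediate
15 | phloroglucinol | Oc1cc(O)cc(O)c1 | starting material
16 | 1-(2,4,6-trihydroxyphenyl)butan-1-one | CCCC(=O)c1c(O)cc(O)cc1O | intermediate
17 | 1-(2,6-dihydroxy-4-methoxyphenyl)butan-1-one | CCCC(=O)c1c(O)cc(OC)cc1O | intermediate
18 | 1-{3-[(dimethylamino)methyl]-2,6-dihydroxy-4-methoxyphenyl}butan-1-one | CCCC(=O)c1c(O)cc(OC)c(CN(C)C)c1O | intermediate
19 | 2-butanoyl-3-hydroxy-5-methoxy-6-methylidenecyclohexa-2,4-dien-1-one | C=C1C(OC)=CC(O)=C(C(=O)CCC)C1=O | intermediate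
20 | elaphopilosin A, (4R)-2-butanoyl-6-[(3-butanoyl-2,4-dihydroxy-6-methoxyphenyl)methyl]-3,5-dihydroxy-4-methyl-4-(3-methylbut-2-en-1-yl)cyclohexa-2,5-dien-1-one | CCCC(=O)C1=C(O)[C@](C)(CC=C(C)C)C(O)=C(Cc2c(OC)cc(O)c(C(=O)CCC)c2O)C1=O | target

Total step count: 12. Longest linear sequence: 7 (steps 1, 2, 3, 6, 7, 8, 12).

**Steps most likely to fail**

**1. Step 6.**
- Proton transfer from the propyl alpha-CH2 of the pyrone to the enolate may outrun carbonyl addition.
- Conjugate attack at pyrone position 6 may compete.
- The acetal-lactone enolate may fragment on warming before it reacts.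
- The cascade may stall after the first acylation.
- Incomplete facial selectivity lowers the enantiomeric purity directly, because the controlling acetal centre leaves in the same operation.

The fallback uses known chemistry, sets out from 16 and comes back at 14. C-Methylation of 16 (MeI, KOH, aqueous MeOH) gives 1-(2,4,6-trihydroxy-3-methylphenyl)butan-1-one F1. Alkylative dearomatisation at the methyl-bearing carbon (prenyl bromide, aqueous KOH, 0 °C) gives the racemic ring A monomer F2. Preparative chromatography on a chiral stationary phase separates 14 from its (4S)-enantiomer F3.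

**2. Step 12.**
- The quinone methide may be captured by a second molecule of the Mannich base or by oxygen instead of carbon.
- The methylene bridge may exchange by retro-addition on heating, which scrambles the two halves.

The fallback sets out from 17 and comes back at 20. Vilsmeier–Haack formylation (POCl3, DMF) of 17 gives 3-butanoyl-2,4-dihydroxy-6-methoxybenzaldehyde F4. Proline-catalysed Knoevenagel condensation with 14 at room temperature gives the arylidene trione F5. This is reduced in the same flask by diethyl 2,6-dimethyl-1,4-dihydropyridine-3,5-dicarboxylate (three-component reductive alkylation) to 20, so no free quinone methide pool is present.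

**3. Step 7.**
- The aldehyde may be held back as its cyclic lactol.
- The lithium salt of the substrate may precipitate.
- The basic ylide may enolise the aldehyde.

The fallback sets out from 12 and comes back at 14. A second Mitsunobu etherification (Me3SiCH2CH2OH, PPh3, DIAD) caps the acidic enol and gives the neutral bis(silylethyl) enol ether aldehyde F6. A Wittig reaction with a slight excess of the same ylide gives the prenyl compound F7. Bu4NF then removes both silylethyl groups at once to give 14.

**Further compounds**
F1 | step 6 | 1-(2,4,6-trihydroxy-3-methylphenyl)butan-1-one | CCCC(=O)c1c(O)cc(O)c(C)c1O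
F2 | step 6 | racemic 2-butanoyl-3,5-dihydroxy-4-methyl-4-(3-methylbut-2-en-1-yl)cyclohexa-2,5-dien-1-one | CCCC(=O)C1=C(O)C(C)(CC=C(C)C)C(O)=CC1=O
F3 | step 6 | (4S)-2-butanoyl-3,5-dihydroxy-4-methyl-4-(3-methylbut-2-en-1-yl)cyclohexa-2,5-dien-1-one | CCCC(=O)C1=C(O)[C@@](C)(CC=C(C)C)C(O)=CC1=O
F4 | step 12 | 3-butanoyl-2,4-dihydroxy-6-methoxybenzaldehyde | CCCC(=O)c1c(O)cc(OC)c(C=O)c1O
F5 | step 12 | arylidene trione from 14 and F4 (C6=CH–aryl, quaternary centre as in 14) | CCCC(=O)C1=C(O)[C@](C)(CC=C(C)C)C(=O)C(=Cc2c(OC)cc(O)c(C(=O)CCC)c2O)C1=O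
F6 | step 7 | 2-[(1S)-3-butanoyl-1-methyl-6-oxo-2,4-bis[2-(trimethylsilyl)ethoxy]cyclohexa-2,4-dien-1-yl]acetaldehyde | CCCC(=O)C1=C(OCC[Si](C)(C)C)[C@](C)(CC=O)C(=O)C=C1OCC[Si](C)(C)C
F7 | step 7 | (6S)-4-butanoyl-6-methyl-6-(3-methylbut-2-en-1-yl)-3,5-bis[2-(trimethylsilyl)ethoxy]cyclohexa-2,4-dien-1-one | CCCC(=O)C1=C(OCC[Si](C)(C)C)[C@](C)(CC=C(C)C)C(=O)C=C1OCC[Si](C)(C)C
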